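**Plan**

- Ring B is numbered C1 (O–ring A, the 2,4,6-trioxygenated ring), C2 (O–ring D), C3 (OH), C4 (O–ring C), C5 (OH), C6 (H). The retrosynthesis cuts, in order, the eleven O–benzyl bonds, the aryl C–O bond between ring D and O–C2, the C5 O–benzyl bond, and then the C5–C6 bond of ring B.
- Cutting C5–C6 and rejoining C2 to C5 gives a 4-hydroxycyclobutenone. C2–C5 with their four contiguous oxygens are the four carbons of squaric acid. C1 (with its ring A ether) and the unsubstituted C6 are a 1-(aryloxy)vinyl group, and the C1–C2 bond is cut last, to a vinyllithium and a benzyl aryl squarate.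
- Forward: ring A phenol → ethynyl ether → 1-stannylvinyl ether; squaric acid → dichloride → mixed benzyl/ring C squarate; vinyllithium addition; thermal ring expansion closes ring B, the only ring formed. Then C5 benzylation, copper-mediated attachment of ring D and global hydrogenolysis.
- Stereochemistry: the target has no stereocentre. The single stereocentre of the route, the carbinol carbon of the cyclobutenone, is racemic and becomes aromatic C2.

Key step: step 10

**Route**

Step 1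
Reactants: 1 2,4,6-trihydroxybenzaldehyde
Product: 2 2,4,6-tris(benzyloxy)benzaldehyde
Conditions: BnBr (3.5 equiv), K2CO3, DMF, rt → 60 °C
Reagents that add atoms: benzyl bromide, BrCc1ccccc1
Why: Williamson etherification of the three phenoxides should occur on oxygen, because the formyl group lowers the ring nucleophilicity that otherwise leads to C-benzylation of phloroglucinols.

Step 2
Reactants: 2 2,4,6-tris(benzyloxy)benzaldehyde
Product: 4 2,4,6-tris(benzyloxy)phenol, via 2,4,6-tris(benzyloxy)phenyl formate 3 (not isolated)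
Conditions: mCPBA, CH2Cl2, 0 °C → rt; then K2CO3 (cat.), MeOH, rt
Reagents that add atoms: 3-chloroperoxybenzoic acid, OOC(=O)c1cccc(Cl)c1
Why: In this Baeyer–Villiger (Dakin-type) oxidation the electron-rich trialkoxyaryl group migrates in preference to hydride, and methanolysis of the aryl formate frees the phenol.

Step 3
Reactants: 4 2,4,6-tris(benzyloxy)phenol
Product: 5 1,3,5-tris(benzyloxy)-2-{[(E)-1,2-dichloroethenyl]oxy}benzene
Conditions: Cl2C=CHCl, K2CO3, DMF, 70 °C
Reagents that add atoms: trichloroethylene, ClC=C(Cl)Cl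
Why: The phenoxide adds anti across dichloroacetylene formed in the flask by dehydrochlorination of trichloroethylene, a known route to aryl (E)-1,2-dichlorovinyl ethers, and the small linear electrophile should tolerate the two ortho benzyloxy groups.

Step 4
Reactants: 5 1,3,5-tris(benzyloxy)-2-{[(E)-1,2-dichloroethenyl]oxy}benzene
Product: 8 1,3,5-tris(benzyloxy)-2-(ethynyloxy)benzene, via chloroethynyl aryl ether 6 (not isolated), via lithium aryloxyacetylide 7 (not isolated)
Conditions: n-BuLi (2.3 equiv), THF, −78 → −40 °C; then aq NH4Cl, −78 °C; crude 8 kept cold and used at once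
Reagents that add atoms: none
Why: Base-induced dehydrochlorination to the chloroalkyne followed by chlorine–lithium exchange is the standard conversion of 1,2-dichlorovinyl ethers into alkynyl ethers, and at −78 °C it should outpace deprotonation of the benzyl ethers.

Step 5
Reactants: 8 1,3,5-tris(benzyloxy)-2-(ethynyloxy)benzene
Product: 9 tributyl{1-[2,4,6-tris(benzyloxy)phenoxy]ethenyl}stannane
Conditions: Bu3SnH, Pd(PPh3)4 (2 mol %), THF, 0 °C; chromatography on Et3N-deactivated silica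
Reagents that add atoms: tributyltin hydride, CCCC[SnH](CCCC)CCCC
Why: Palladium-catalysed hydrostannation of alkynyl ethers is a syn addition that puts hydrogen on the β-carbon and tin on the oxygen-bearing carbon, which should give the 1-(aryloxy)vinylstannane.

Step 6
Reactants: 10 3,4,5-tris(benzyloxy)benzaldehyde
Product: 12 3,4,5-tris(benzyloxy)phenol, via 3,4,5-tris(benzyloxy)phenyl formate 11 (not isolated)
Conditions: mCPBA, CH2Cl2, 0 °C → rt; then K2CO3 (cat.), MeOH, rt
Reagents that add atoms: 3-chloroperoxybenzoic acid, OOC(=O)c1cccc(Cl)c1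
Why: Baeyer–Villiger (Dakin-type) oxidation with aryl migration favoured by the para benzyloxy group, then methanolysis of the formate, is the usual way from this aldehyde to the phenol.

Step 7
Reactants: 13 squaric acid
Product: 14 3,4-dichlorocyclobut-3-ene-1,2-dione (squaryl dichloride)
Conditions: (COCl)2, DMF (cat.), CH2Cl2, reflux
Reagents that add atoms: oxalyl chloride, O=C(Cl)C(=O)Cl
Why: Vilsmeier-type activation turns the two vinylogous acid hydroxyls into vinylogous acid chlorides, the standard preparation of this dichloride.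

Step 8
Reactants: 14 3,4-dichlorocyclobut-3-ene-1,2-dione; 12 3,4,5-tris(benzyloxy)phenol
Product: 16 3-(benzyloxy)-4-[3,4,5-tris(benzyloxy)phenoxy]cyclobut-3-ene-1,2-dione, via 3-(benzyloxy)-4-chlorocyclobut-3-ene-1,2-dione 15 (not isolated)
Conditions: BnOH (1.0 equiv), i-Pr2NEt, CH2Cl2, −78 °C; then 12, i-Pr2NEt, −78 → 0 °C
Reagents that add atoms: benzyl alcohol, OCc1ccccc1
Why: Two successive addition–eliminations at the vinylogous acid chloride carbons should be separable, because the first benzyloxy donor deactivates the remaining chloride, which is then displaced through oxygen by the phenoxide of 12 under amine base.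

Step 9
Reactants: 9 tributyl{1-[2,4,6-tris(benzyloxy)phenoxy]ethenyl}stannane; 16 3-(benzyloxy)-4-[3,4,5-tris(benzyloxy)phenoxy]cyclobut-3-ene-1,2-dione
Product: 19 racemic 3-(benzyloxy)-4-hydroxy-2-[3,4,5-tris(benzyloxy)phenoxy]-4-{1-[2,4,6-tris(benzyloxy)phenoxy]vinyl}cyclobut-2-en-1-one, via 1-[2,4,6-tris(benzyloxy)phenoxy]vinyllithium 17 (not isolated), via lithium cyclobutenone alkoxide 18 (not isolated)
Conditions: n-BuLi (0.95 equiv), THF, −78 °C; cannulated into 16, THF, −78 °C; aq NH4Cl, −78 °C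
Reagents that add atoms: none
Why: Tin–lithium exchange gives the vinyllithium, whose 1,2-addition should go to the carbonyl next to the C–OBn carbon, since that carbonyl is conjugated only with the weaker aryloxy donor whereas the other is a vinylogous benzyl ester, and the new carbinol stereocentre forms as the racemate.

Step 10
Reactants: 19 racemic 3-(benzyloxy)-4-hydroxy-2-[3,4,5-tris(benzyloxy)phenoxy]-4-{1-[2,4,6-tris(benzyloxy)phenoxy]vinyl}cyclobut-2-en-1-one
Product: 22 3-(benzyloxy)-5-[2,4,6-tris(benzyloxy)phenoxy]-2-[3,4,5-tris(benzyloxy)phenoxy]benzene-1,4-diol, via (Z)-dienylketene 20 (not isolated), via cyclohexa-2,4-dienone tautomer 21 (not isolated)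
Conditions: toluene (degassed), 110 °C, Ar
Reagents that add atoms: none
Why: Heating should open the cyclobutenone by conrotatory 4π electrocyclic cleavage of the bond between the carbonyl and the carbinol carbon to give dienylketene 20, whose ketene carbon then bonds to the vinyl CH2 terminus in a thermally allowed disrotatory 6π electrocyclization that forms the C5–C6 bond and the six-membered ring B as dienone 21, which tautomerizes to the aromatic hydroquinone. The closest known reaction type is the Moore rearrangement of squarate-derived 4-alkenyl-4-hydroxycyclobutenones, including 4-(1-alkoxyvinyl) cases, to polyoxygenated hydroquinones. No stereocentre is created, since the racemic carbinol carbon becomes aromatic C2. The selectivity needed is torquoselectivity: the donor hydroxyl on the carbinol carbon rotates outward, so the vinyl group rotates inward and lies cis to the ketene, the only geometry that can cyclize. The substitution pattern of ring B is fixed beforehand by the regiochemistry of step 9, and oxygen is excluded so that the electron-rich hydroquinone does not go on to the quinone.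

Step 11
Reactants: 22 3-(benzyloxy)-5-[2,4,6-tris(benzyloxy)phenoxy]-2-[3,4,5-tris(benzyloxy)phenoxy]benzene-1,4-diol
Product: 23 2,4-bis(benzyloxy)-6-[2,4,6-tris(benzyloxy)phenoxy]-3-[3,4,5-tris(benzyloxy)phenoxy]phenol
Conditions: BnBr (1.05 equiv), K2CO3, acetone (degassed), rt, Ar
Reagents that add atoms: benzyl bromide, BrCc1ccccc1
Why: Williamson etherification with one equivalent of benzyl bromide should take the C5 phenoxide, which has a free ortho position, in preference to the C2 phenoxide buried between the C3 benzyloxy group and the 2,6-disubstituted ring A ether.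

Step 12
Reactants: 24 5-bromo-1,2,3-trimethoxybenzene
Product: 25 5-bromobenzene-1,2,3-triol
Conditions: BBr3, CH2Cl2, −78 °C → rt; then H2O
Reagents that add atoms: none
Why: Lewis acid demethylation of aryl methyl ethers by BBr3 leaves the aryl bromide untouched.

Step 13
Reactants: 25 5-bromobenzene-1,2,3-triol
Product: 26 5-bromo-1,2,3-tris(benzyloxy)benzene
Conditions: BnBr (3.5 equiv), K2CO3, DMF, 60 °C, Ar
Reagents that add atoms: benzyl bromide, BrCc1ccccc1
Why: Williamson etherification of the three pyrogallol phenoxides under argon is routine.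

Step 14
Reactants: 26 5-bromo-1,2,3-tris(benzyloxy)benzene
Product: 29 [3,4,5-tris(benzyloxy)phenyl]boronic acid, via 3,4,5-tris(benzyloxy)phenyllithium 27 (not isolated), via lithium aryltriisopropoxyborate 28 (not isolated)
Conditions: n-BuLi, THF, −78 °C; B(Oi-Pr)3, −78 °C → rt; then 1 M HCl
Reagents that add atoms: triisopropyl borate, CC(C)OB(OC(C)C)OC(C)C; water, O
Why: Bromine–lithium exchange is faster than benzylic or ring deprotonation at −78 °C, and trapping the aryllithium with the borate followed by acid hydrolysis is the standard lithiation–borylation route to an arylboronic acid.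

Step 15
Reactants: 23 2,4-bis(benzyloxy)-6-[2,4,6-tris(benzyloxy)phenoxy]-3-[3,4,5-tris(benzyloxy)phenoxy]phenol; 29 [3,4,5-tris(benzyloxy)phenyl]boronic acid (2.5 equiv)
Product: 30 1,3-bis(benzyloxy)-5-[2,4,6-tris(benzyloxy)phenoxy]-2,4-bis[3,4,5-tris(benzyloxy)phenoxy]benzene
Conditions: Cu(OAc)2, pyridine, 4 Å MS, CH2Cl2, dry air, rt
Reagents that add atoms: none
Why: In the Chan–Lam coupling the phenoxide and the aryl group meet on copper (divalent copper, reoxidised by air) and C–O reductive elimination follows at room temperature without strong base, a process known to tolerate phenols with two ortho substituents and to work well with electron-rich arylboronic acids.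

Step 16
Reactants: 30 1,3-bis(benzyloxy)-5-[2,4,6-tris(benzyloxy)phenoxy]-2,4-bis[3,4,5-tris(benzyloxy)phenoxy]benzene
Product: 31 5-(2,4,6-trihydroxyphenoxy)-2,4-bis(3,4,5-trihydroxyphenoxy)benzene-1,3-diol (CNP0304743.0)
Conditions: H2 (1 atm), Pd/C, THF–MeOH, rt; filtration and concentration under Ar
Reagents that add atoms: none
Why: Hydrogenolysis of all eleven benzyl ethers over palladium on carbon leaves the diaryl ether bonds and the arenes untouched and should deliver the free polyphenol.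

**Compound list**

1 | 2,4,6-trihydroxybenzaldehyde | O=Cc1c(O)cc(O)cc1O | starting material
2 | 2,4,6-tris(benzyloxy)benzaldehyde | O=Cc1c(OCc2ccccc2)cc(OCc2ccccc2)cc1OCc1ccccc1 | intermediate
3 | 2,4,6-tris(benzyloxy)phenyl formate | O=COc1c(OCc2ccccc2)cc(OCc2ccccc2)cc1OCc1ccccc1 | intermediate
4 | 2,4,6-tris(benzyloxy)phenol | Oc1c(OCc2ccccc2)cc(OCc2ccccc2)cc1OCc1ccccc1 | intermediate
5 | 1,3,5-tris(benzyloxy)-2-{[(E)-1,2-dichloroethenyl]oxy}benzene | Cl/C=C(/Cl)Oc1c(OCc2ccccc2)cc(OCc2ccccc2)cc1OCc1ccccc1 | intermediate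
6 | 1,3,5-tris(benzyloxy)-2-[(chloroethynyl)oxy]benzene | ClC#COc1c(OCc2ccccc2)cc(OCc2ccccc2)cc1OCc1ccccc1 | intermediate
7 | lithium [2,4,6-tris(benzyloxy)phenoxy]acetylide | [Li]C#COc1c(OCc2ccccc2)cc(OCc2ccccc2)cc1OCc1ccccc1 | intermediate
8 | 1,3,5-tris(benzyloxy)-2-(ethynyloxy)benzene | C#COc1c(OCc2ccccc2)cc(OCc2ccccc2)cc1OCc1ccccc1 | intermediate
9 | tributyl{1-[2,4,6-tris(benzyloxy)phenoxy]ethenyl}stannane | C=C(Oc1c(OCc2ccccc2)cc(OCc2ccccc2)cc1OCc1ccccc1)[Sn](CCCC)(CCCC)CCCC | intermediate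
10 | 3,4,5-tris(benzyloxy)benzaldehyde | O=Cc1cc(OCc2ccccc2)c(OCc2ccccc2)c(OCc2ccccc2)c1 | starting material
11 | 3,4,5-tris(benzyloxy)phenyl formate | O=COc1cc(OCc2ccccc2)c(OCc2ccccc2)c(OCc2ccccc2)c1 | intermediate
12 | 3,4,5-tris(benzyloxy)phenol | Oc1cc(OCc2ccccc2)c(OCc2ccccc2)c(OCc2ccccc2)c1 | intermediate
13 | squaric acid | OC1=C(O)C(=O)C1=O | starting material
14 | 3,4-dichlorocyclobut-3-ene-1,2-dione | ClC1=C(Cl)C(=O)C1=O | intermediate
15 | 3-(benzyloxy)-4-chlorocyclobut-3-ene-1,2-dione | ClC1=C(OCc2ccccc2)C(=O)C1=O | intermediate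
16 | 3-(benzyloxy)-4-[3,4,5-tris(benzyloxy)phenoxy]cyclobut-3-ene-1,2-dione | O=C1C(=O)C(OCc2ccccc2)=C1Oc1cc(OCc2ccccc2)c(OCc2ccccc2)c(OCc2ccccc2)c1 | intermediate
17 | 1-[2,4,6-tris(benzyloxy)phenoxy]vinyllithium | [Li]C(=C)Oc1c(OCc2ccccc2)cc(OCc2ccccc2)cc1OCc1ccccc1 | intermediate
18 | lithium alkoxide of 19 (racemic) | O=C1C(Oc2cc(OCc3ccccc3)c(OCc3ccccc3)c(OCc3ccccc3)c2)=C(OCc2ccccc2)C1(O[Li])C(=C)Oc1c(OCc2ccccc2)cc(OCc2ccccc2)cc1OCc1ccccc1 | intermediate
19 | racemic 3-(benzyloxy)-4-hydroxy-2-[3,4,5-tris(benzyloxy)phenoxy]-4-{1-[2,4,6-tris(benzyloxy)phenoxy]vinyl}cyclobut-2-en-1-one | O=C1C(Oc2cc(OCc3ccccc3)c(OCc3ccccc3)c(OCc3ccccc3)c2)=C(OCc2ccccc2)C1(O)C(=C)Oc1c(OCc2ccccc2)cc(OCc2ccccc2)cc1OCc1ccccc1 | intermediate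
20 | (Z)-dienylketene from ring opening of 19 (aryloxy ketene carbon and 1-(aryloxy)vinyl group cis on the central C=C) | O=C=C(Oc1cc(OCc2ccccc2)c(OCc2ccccc2)c(OCc2ccccc2)c1)/C(OCc1ccccc1)=C(O)\C(=C)Oc1c(OCc2ccccc2)cc(OCc2ccccc2)cc1OCc1ccccc1 | intermediate
21 | 3-(benzyloxy)-4-hydroxy-5-[2,4,6-tris(benzyloxy)phenoxy]-2-[3,4,5-tris(benzyloxy)phenoxy]cyclohexa-2,4-dien-1-one | O=C1CC(Oc2c(OCc3ccccc3)cc(OCc3ccccc3)cc2OCc2ccccc2)=C(O)C(OCc2ccccc2)=C1Oc1cc(OCc2ccccc2)c(OCc2ccccc2)c(OCc2ccccc2)c1 | intermediate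
22 | 3-(benzyloxy)-5-[2,4,6-tris(benzyloxy)phenoxy]-2-[3,4,5-tris(benzyloxy)phenoxy]benzene-1,4-diol | Oc1cc(Oc2c(OCc3ccccc3)cc(OCc3ccccc3)cc2OCc2ccccc2)c(O)c(OCc2ccccc2)c1Oc1cc(OCc2ccccc2)c(OCc2ccccc2)c(OCc2ccccc2)c1 | intermediate
23 | 2,4-bis(benzyloxy)-6-[2,4,6-tris(benzyloxy)phenoxy]-3-[3,4,5-tris(benzyloxy)phenoxy]phenol | O(Cc1ccccc1)c1cc(Oc2c(OCc3ccccc3)cc(OCc3ccccc3)cc2OCc2ccccc2)c(O)c(OCc2ccccc2)c1Oc1cc(OCc2ccccc2)c(OCc2ccccc2)c(OCc2ccccc2)c1 | intermediate
24 | 5-bromo-1,2,3-trimethoxybenzene | COc1cc(Br)cc(OC)c1OC | starting material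
25 | 5-bromobenzene-1,2,3-triol | Oc1cc(Br)cc(O)c1O | intermediate
26 | 5-bromo-1,2,3-tris(benzyloxy)benzene | Brc1cc(OCc2ccccc2)c(OCc2ccccc2)c(OCc2ccccc2)c1 | intermediate
27 | 3,4,5-tris(benzyloxy)phenyllithium | [Li]c1cc(OCc2ccccc2)c(OCc2ccccc2)c(OCc2ccccc2)c1 | intermediate
28 | lithium triisopropoxy[3,4,5-tris(benzyloxy)phenyl]borate | [Li+].CC(C)O[B-](OC(C)C)(OC(C)C)c1cc(OCc2ccccc2)c(OCc2ccccc2)c(OCc2ccccc2)c1 | intermediate
29 | [3,4,5-tris(benzyloxy)phenyl]boronic acid | OB(O)c1cc(OCc2ccccc2)c(OCc2ccccc2)c(OCc2ccccc2)c1 | intermediate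
30 | 1,3-bis(benzyloxy)-5-[2,4,6-tris(benzyloxy)phenoxy]-2,4-bis[3,4,5-tris(benzyloxy)phenoxy]benzene | O(Cc1ccccc1)c1cc(Oc2c(OCc3ccccc3)cc(OCc3ccccc3)cc2OCc2ccccc2)c(Oc2cc(OCc3ccccc3)c(OCc3ccccc3)c(OCc3ccccc3)c2)c(OCc2ccccc2)c1Oc1cc(OCc2ccccc2)c(OCc2ccccc2)c(OCc2ccccc2)c1 | intermediate
31 | 5-(2,4,6-trihydroxyphenoxy)-2,4-bis(3,4,5-trihydroxyphenoxy)benzene-1,3-diol (CNP0304743.0) | Oc1cc(O)c(Oc2cc(O)c(Oc3cc(O)c(O)c(O)c3)c(O)c2Oc2cc(O)c(O)c(O)c2)c(O)c1 | target

**Step count and risks**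

Total step count: 16. Longest linear sequence: 10 steps (1, 2, 3, 4, 5, 9, 10, 11, 15, 16).

Steps most likely to fail:

1. Step 15 (attachment of ring D). Copper phenoxide formation and aryl transfer may be too slow at a hydroxyl flanked by a benzyloxy group and a 2,6-disubstituted aryloxy group, so that protodeboronation and homocoupling of the boronic acid or oxidative degradation of the electron-rich phenol take over. The fallback is a metal-free arylation by ligand coupling at trivalent iodine; it sets out from bromide 26 and returns at 30. Bromine–lithium exchange (through 27) and quenching with iodine should give 5-iodo-1,2,3-tris(benzyloxy)benzene F1. Oxidation with mCPBA and TsOH·H2O in MeCN should give [hydroxy(tosyloxy)iodo]-3,4,5-tris(benzyloxy)benzene F2, which is trapped in the same flask by 1,3,5-trimethoxybenzene to give [3,4,5-tris(benzyloxy)phenyl](2,4,6-trimethoxyphenyl)iodonium tosylate F3. Phenol 23 with t-BuOK in toluene at rt is then arylated by F3, the more electron-rich trimethoxyphenyl group staying on iodine, to give 30.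

2. Step 9 (addition to the mixed squarate). Discrimination between the two carbonyls by a benzyloxy versus an aryloxy donor may be incomplete, and attack at the aryloxy-bearing ring carbon with loss of phenoxide may compete. The fallback removes the regiochemical question; it sets out from dichloride 14 and returns at 19. Dichloride 14 with two equivalents of phenol 12 and i-Pr2NEt should give the symmetric 3,4-bis[3,4,5-tris(benzyloxy)phenoxy]cyclobut-3-ene-1,2-dione F4. Vinyllithium 17 adds to either carbonyl with the same result, giving the lithium alkoxide adduct F5, which is silylated in the flask with TESOTf to the triethylsilyl ether F6. Benzyl alcohol with a catalytic amount of lithium benzyloxide (THF, −40 °C) should then exchange only the aryloxy group on the enone β-carbon, by addition–elimination at the vinylogous aryl ester, to give the 3-benzyloxy triethylsilyl ether F7. Buffered fluoride (TBAF, AcOH, 0 °C) frees alcohol 19.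

3. Step 11 (mono-benzylation of the hydroquinone). Steric discrimination between the two phenols may be incomplete, giving double or misplaced alkylation, and the hydroquinone may oxidise to the quinone under base. The fallback differentiates the two oxygens before ring B exists; it sets out from 19 and returns at 23. Silylation of the tertiary alcohol (TBSOTf, 2,6-lutidine, CH2Cl2, −78 → 0 °C) should give the tert-butyldimethylsilyl ether F8. The same thermal ring expansion (toluene, 110 °C), through the silyloxy dienylketene F9 and the silyloxy cyclohexadienone F10, should give 3-(benzyloxy)-4-(tert-butyldimethylsilyloxy)-5-[2,4,6-tris(benzyloxy)phenoxy]-2-[3,4,5-tris(benzyloxy)phenoxy]phenol F11, in which only the C5 hydroxyl is free. Benzylation (BnBr, K2CO3, acetone) gives the fully protected silyl ether F12, and TBAF in THF at 0 °C uncovers the C2 hydroxyl to give 23.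

**Further compounds**

F1 | step 15 | 5-iodo-1,2,3-tris(benzyloxy)benzene | Ic1cc(OCc2ccccc2)c(OCc2ccccc2)c(OCc2ccccc2)c1
F2 | step 15 | [hydroxy(tosyloxy)iodo]-3,4,5-tris(benzyloxy)benzene | Cc1ccc(cc1)S(=O)(=O)OI(O)c1cc(OCc2ccccc2)c(OCc2ccccc2)c(OCc2ccccc2)c1
F3 | step 15 | [3,4,5-tris(benzyloxy)phenyl](2,4,6-trimethoxyphenyl)iodonium 4-methylbenzenesulfonate | COc1cc(OC)c([I+]c2cc(OCc3ccccc3)c(OCc3ccccc3)c(OCc3ccccc3)c2)c(OC)c1.Cc1ccc(S(=O)(=O)[O-])cc1
F4 | step 9 | 3,4-bis[3,4,5-tris(benzyloxy)phenoxy]cyclobut-3-ene-1,2-dione | O=C1C(=O)C(Oc2cc(OCc3ccccc3)c(OCc3ccccc3)c(OCc3ccccc3)c2)=C1Oc1cc(OCc2ccccc2)c(OCc2ccccc2)c(OCc2ccccc2)c1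
F5 | step 9 | racemic lithium 4-oxo-2,3-bis[3,4,5-tris(benzyloxy)phenoxy]-1-{1-[2,4,6-tris(benzyloxy)phenoxy]vinyl}cyclobut-2-en-1-olate | O=C1C(Oc2cc(OCc3ccccc3)c(OCc3ccccc3)c(OCc3ccccc3)c2)=C(Oc2cc(OCc3ccccc3)c(OCc3ccccc3)c(OCc3ccccc3)c2)C1(O[Li])C(=C)Oc1c(OCc2ccccc2)cc(OCc2ccccc2)cc1OCc1ccccc1
F6 | step 9 | racemic 4-(triethylsilyloxy)-2,3-bis[3,4,5-tris(benzyloxy)phenoxy]-4-{1-[2,4,6-tris(benzyloxy)phenoxy]vinyl}cyclobut-2-en-1-one | O=C1C(Oc2cc(OCc3ccccc3)c(OCc3ccccc3)c(OCc3ccccc3)c2)=C(Oc2cc(OCc3ccccc3)c(OCc3ccccc3)c(OCc3ccccc3)c2)C1(O[Si](CC)(CC)CC)C(=C)Oc1c(OCc2ccccc2)cc(OCc2ccccc2)cc1OCc1ccccc1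
F7 | step 9 | racemic 3-(benzyloxy)-4-(triethylsilyloxy)-2-[3,4,5-tris(benzyloxy)phenoxy]-4-{1-[2,4,6-tris(benzyloxy)phenoxy]vinyl}cyclobut-2-en-1-one | O=C1C(Oc2cc(OCc3ccccc3)c(OCc3ccccc3)c(OCc3ccccc3)c2)=C(OCc2ccccc2)C1(O[Si](CC)(CC)CC)C(=C)Oc1c(OCc2ccccc2)cc(OCc2ccccc2)cc1OCc1ccccc1
F8 | step 11 | racemic 3-(benzyloxy)-4-(tert-butyldimethylsilyloxy)-2-[3,4,5-tris(benzyloxy)phenoxy]-4-{1-[2,4,6-tris(benzyloxy)phenoxy]vinyl}cyclobut-2-en-1-one | O=C1C(Oc2cc(OCc3ccccc3)c(OCc3ccccc3)c(OCc3ccccc3)c2)=C(OCc2ccccc2)C1(O[Si](C)(C)C(C)(C)C)C(=C)Oc1c(OCc2ccccc2)cc(OCc2ccccc2)cc1OCc1ccccc1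
F9 | step 11 | (Z)-silyloxy dienylketene from ring opening of F8 | O=C=C(Oc1cc(OCc2ccccc2)c(OCc2ccccc2)c(OCc2ccccc2)c1)/C(OCc1ccccc1)=C(O[Si](C)(C)C(C)(C)C)\C(=C)Oc1c(OCc2ccccc2)cc(OCc2ccccc2)cc1OCc1ccccc1
F10 | step 11 | 3-(benzyloxy)-4-(tert-butyldimethylsilyloxy)-5-[2,4,6-tris(benzyloxy)phenoxy]-2-[3,4,5-tris(benzyloxy)phenoxy]cyclohexa-2,4-dien-1-one | O=C1CC(Oc2c(OCc3ccccc3)cc(OCc3ccccc3)cc2OCc2ccccc2)=C(O[Si](C)(C)C(C)(C)C)C(OCc2ccccc2)=C1Oc1cc(OCc2ccccc2)c(OCc2ccccc2)c(OCc2ccccc2)c1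
F11 | step 11 | 3-(benzyloxy)-4-(tert-butyldimethylsilyloxy)-5-[2,4,6-tris(benzyloxy)phenoxy]-2-[3,4,5-tris(benzyloxy)phenoxy]phenol | Oc1cc(Oc2c(OCc3ccccc3)cc(OCc3ccccc3)cc2OCc2ccccc2)c(O[Si](C)(C)C(C)(C)C)c(OCc2ccccc2)c1Oc1cc(OCc2ccccc2)c(OCc2ccccc2)c(OCc2ccccc2)c1
F12 | step 11 | tert-butyl{2,4-bis(benzyloxy)-6-[2,4,6-tris(benzyloxy)phenoxy]-3-[3,4,5-tris(benzyloxy)phenoxy]phenoxy}dimethylsilane | O(Cc1ccccc1)c1cc(Oc2c(OCc3ccccc3)cc(OCc3ccccc3)cc2OCc2ccccc2)c(O[Si](C)(C)C(C)(C)C)c(OCc2ccccc2)c1Oc1cc(OCc2ccccc2)c(OCc2ccccc2)c(OCc2ccccc2)c1
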